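Elm at 0 °C ends higher than oak at −5 °C, with 29.5% of target against 24.3%. Yet elm's solid substrate reads 0% at 8.00 min, so where is the other 70.5%?

| setting | elm | oak | flask |
|---|---|---|---|
| solid substrate | 1.5 M | 1.5 M | 1.5 M |
| temperature | 0 °C | −5 °C | 0 °C |
| remark | the very flask that is asked about, followed so far | run made earlier |  |
| time |  |  | 10 min |

| run | time / min | target / % | solid substrate / % |
|---|---|---|---|
| elm | 0.667 | 2.3 | 74.1 |
| elm | 2.00 | 11.6 | 30.0 |
| elm | 4.00 | 24.3 | 0 |
| elm | 6.00 | 28.5 | 0.7 |
| elm | 8.00 | 29.5 | 0 |
| oak | 0.667 | 1.4 | 75.3 |
| oak | 2.00 | 8.0 | 38.5 |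
| oak | 4.00 | 19.0 | 0.6 |
| oak | 6.00 | 22.8 | 0.1 |
| oak | 8.00 | 24.3 | 0.4 |

(standard deviation of a reading: 1 percentage point)

1. target, in percent of the solid substrate first charged, at 10 min
2. the remedy with the largest gain of target, or "none" below 2 percentage points (spring / dawn / summer / none)
3. target present, with what was taken out counted in, in percent of the solid substrate first charged, after dawn
4. target present, with what was taken out counted in, in percent of the solid substrate first charged, after summer

- spring: at 10 min take out 90% of the target then present, then wait 20 min
- dawn: at 10 min raise the temperature by 10 K, then wait 20 min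
- summer: change nothing and wait 20 min more

- given per volume of solution although it is solid: solid substrate
- removed target is counted in
- at the start none of the solid substrate is in solution

Is that unseen share still feeding target? Over elm's last two readings target rose 1 percentage point, against a scatter of 1 point, and oak rose 1.5 points. Both rises are of the size of that scatter, so I read a rough creep and no more.

So I divide the unseen share by its rate of rise and call the result the drain time: 141 min. I let the unseen share shrink exponentially with that time, and it all ends as target. This gives 30.5% at 10 min and 39.7% after summer, so on my reckoning the asked flask is still rising.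

Does taking target out help? I assume target does not flow back, so spring gains what summer gains, 9.2 points.

Does heat help? At 2.00 min elm holds 1.45 times oak's target. I count the rise of 10 K as two such temperature steps, a factor of 2.10, and I let that shorten the drain time to 67.1 min. I then reckon dawn at 48.4%, more than summer, so I choose dawn.

The forecast gave 30% now, 40% after dawn, 30.2% after summer and chose spring, calling the flask “essentially flat” at 10 min.

The flask gives 28.7% now, 66.0% after dawn and 37.5% after summer. The best remedy is dawn, gaining 37 points against 8.8 points for spring and 8.8 points for summer.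

    starting material ⇌ other conformer (K = 1.20, k = 0.00520 s⁻¹, Ea = 73.0 kJ mol⁻¹, ΔH = −73.0 kJ mol⁻¹)
    other conformer ⇌ third conformer (K = 1.10, k = 0.0417 s⁻¹, Ea = 64.0 kJ mol⁻¹, ΔH = −49.0 kJ mol⁻¹)
    starting material → target (k = 0.00736 s⁻¹, Ea = 82.0 kJ mol⁻¹)
    other conformer → decomposition product (k = 3.25 × 10⁻⁵ s⁻¹, Ea = 86.0 kJ mol⁻¹)
    third conformer → third product (k = 0.00726 s⁻¹, Ea = 69.0 kJ mol⁻¹)
    solid substrate ⇌ starting material, rate k6*(cs6 - [starting material]) while solid is left; crystals form when [starting material] > cs6 (solubility = 0.780 M, k = 0.0154 s⁻¹)
    other conformer → isomer of the product (k = 0.00924 s⁻¹, Ea = 83.0 kJ mol⁻¹)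
    starting material ⇌ dormant form (K = 29.2, k = 0.0182 s⁻¹, Ea = 77.0 kJ mol⁻¹, ΔH = −58.0 kJ mol⁻¹)
    (constants at 0 °C)

In this flask, while solid substrate dissolved (62.6% at 1.00 min, 0% at 5.00 min), starting material went over into the dormant form, which stood at 57.2% at 5.00 min beside 25.8% of target. The dormant form then fell, to 54.0% at 10.0 min and 15.0% at 100 min. The drain time gave 39.7% after summer against the flask's 37.5%, but dawn's 66.0% stood above my 48.4%. Carried to this flask left until 100 min, the drain time gives 63.3%, where target stands at 54.4% beside 17.4% of isomer of the product and 12.6% of third product.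

(The readings come from a simulation with made-up constants; the scatter is artificial.)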